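In the first 1.3 h, each catalyst of the ochre run turned over 26.4 times on average. Set beside the same count in the other flasks, that number divided two chemists before the red run was read.

| setting | ochre | blue | violet | red |
|---|---|---|---|---|
| substrate | 0.0500 M | 0.0200 M | 0.0750 M | 0.100 M |
| reagent | 0.0600 M | 0.0300 M | 0.0600 M | 0.0600 M |
| catalyst | 2.50 × 10⁻⁴ M | 2.50 × 10⁻⁴ M | 2.50 × 10⁻⁴ M | 2.50 × 10⁻⁴ M |
| time |  |  |  | 6.6 h |

- ochre run (time / h: [target] / M): 1.3: 0.0066; 2.6: 0.0114; 4.0: 0.0160; 5.3: 0.0194; 6.6: 0.0229
- blue run (time / h: [target] / M): 1.3: 0.0017; 2.6: 0.0032; 4.0: 0.0042; 5.3: 0.0052; 6.6: 0.0060
- violet run (time / h: [target] / M): 1.3: 0.0086; 2.6: 0.0157; 4.0: 0.0217; 5.3: 0.0260; 6.6: 0.0294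

(scatter of a reading: 3 × 10⁻⁴ M)

* how the opening rate goes with [substrate] round the charge of the ochre run: the exponent of the rate at two percent of substrate gone to target (one fixed amount of target, the same in the runs compared)
* how the opening rate goes with [reagent] round the charge of the ochre run: the exponent of the rate at two percent of substrate gone to target
* the blue run starts with 0.0300 M less of substrate and of reagent than the ochre run, and with no target. Compared where both hold the same amount of substrate, once fifteen percent of what the blue run was charged with has turned into target, is the blue run faster, slower or alike (within a tenth)?
* target in the red run at 6.6 h, as a share of the substrate charged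

- Overall: substrate + reagent -> target, with catalyst as catalyst.
- Constant volume, constant temperature.
- What is held in complexes is read along with the free species.
- "The second partner" is reagent.
- An order is taken over about fifteen percent of the charge, up and down.

The first chemist holds the filled-catalyst view: substrate keeps the catalyst loaded, so turnovers come at one fixed pace. She divides the first reading by catalyst and time and gets 20.3 h⁻¹ for ochre and 26.5 h⁻¹ for violet. The pace grew by a factor of 1.31, less than the factor of 1.50 in substrate. Carrying the violet pace to the red run, she expects 175 turnovers in 6.6 h, or 43.7% of the substrate charged.

The second chemist objects that the blue pace, 5.23 h⁻¹, is a quarter of the ochre pace, so the pace is not fixed. He takes the rate as a constant times substrate times reagent and integrates to the middle reading at 4.0 h, where ochre has turned 32.0% of its substrate. The ochre constant is 1.89 M⁻¹ h⁻¹ there and 1.93 M⁻¹ h⁻¹ at the first reading. So he keeps reagent at order one, and he expects blue and ochre to run alike at equal substrate.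

The violet constant, read at the same time, is lower than the ochre one, at 1.79 M⁻¹ h⁻¹. The gap is 5.23%, and one scatter is 1.88% of the ochre reading, so what follows is a coarse reading. I side with him and call the shortfall of the substrate order below one the held share, which I read as the part of the catalyst kept from fresh substrate: 0.132.

As my own approximation, I let the constant scale with substrate to the power minus that share, which gives 1.72 M⁻¹ h⁻¹ for the red run, whose reagent charge equals that of the ochre run. Reagent is the limiting reagent there and allows 60.0% of the substrate. With 1.58 as the integrated ratio, I reckon 35.4 mM of target at 6.6 h, which is 35.4% of the substrate charged and 142 turnovers on average.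

The forecast gives orders of 0.83 in substrate and 1 in reagent, blue alike, and 34.8%, a little lower than my share, and it reads the substrate order so because “k drops mildly as substrate rises”.

The target in the red run at 6.6 h comes to 35.1% of the substrate charged, which is 141 turnovers on average; the orders are 0.85 in substrate and 0.99 in reagent, and blue is alike.

catalyst + substrate ⇌ catalyst-substrate complex, settled at all times (3.470 M⁻¹); catalyst-substrate complex + reagent ⇌ ternary complex, settled at all times (3.550 M⁻¹); ternary complex → target + catalyst (723.6 h⁻¹) The substrate order falls short of one by 0.150. At a fixed reagent charge, the filled-catalyst view has its region at substrate beyond 288 mM, the reciprocal of the first binding constant, where catalyst-substrate complex outweighs free catalyst, and that level is more than the red charge. Carried to the blue run, the held share gives a constant of 2.13 M⁻¹ h⁻¹ and a time of 13.5 h for half its substrate; the blue run takes 13.6 h.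

The data stem from a simulated flask on assumed constants, and the scatter is random.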